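**Retrosynthetic overview**

1. Target ⇐ acid unmasking (O-tBu, O-TES) ⇐ ring C, built last by thermal cyclobutenone ring expansion (4π opening, 6π closure, oxidation) ⇐ 1,2-adduct of a C9 vinyllithium (bromo-triene lactone with rings A, B and the lactone complete) and 3-tert-butoxy-4-isopropylcyclobutenedione (from di-tert-butyl squarate).
2. Enabling feature: ring C is a 2-hydroxy-3-isopropyl-1,4-benzoquinone. Its atoms C11–C12–C13–C14 carry O/OH/iPr/O exactly as a squarate-derived cyclobutenone does, and its other two atoms are the C8=C9 double bond (C8–H) of cycloheptatriene ring B, i.e. the alkenyl arm of a 4-alkenyl-4-hydroxycyclobutenone.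
3. Bromo-triene lactone ⇐ CBS reduction and silylation of a trienone enol lactone ⇐ enol-lactone transposition (saponification to a vinylogous diketonate, re-lactonisation) of the kinetic product of an intramolecular Buchner dearomatisation, which closes rings A and B together on a benzofuranone that already holds the lactone.
4. Diazoketone ⇐ (S)-3,3-disubstituted benzofuranone (C4 quaternary centre by asymmetric phase-transfer Michael addition to tert-butyl acrylate) ⇐ 5-bromo-3-methylbenzofuran-2(3H)-one ⇐ 2-(5-bromo-2-methoxyphenyl)acetic acid.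
5. Ring order: lactone (step 2) → rings A and B (step 6) → ring C (step 13).

Key step: step 13

Remark on locants: C1–C20 are icetexane locants of the target (ring A: C1–C5, C10; ring B: C5–C10, C20; ring C: C8, C9, C11–C14; lactone C19(=O)–O–C6). "Heptanoricetexane" means the A/B/lactone tricycle without C11–C17. Plain numbers are compounds. The target is (1R,4S,5R).

Assumption: the antipode of the phase-transfer catalyst in step 3 that delivers the (S)-adduct is chosen after a test run with both antipodes; the ee can be upgraded by crystallising the acid of step 4.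

Assumption: 2-(5-bromo-2-methoxyphenyl)acetic acid, tert-butyl acrylate and di-tert-butyl squarate are taken as commercial.

**Route**

Step 1
Reactants: 1 2-(5-bromo-2-methoxyphenyl)acetic acid
Product: 2 2-(5-bromo-2-methoxyphenyl)propanoic acid (racemic)
Conditions: LDA (2.2 equiv), THF, −78 → 0 °C; MeI (1.1 equiv), −78 °C → rt; 1 M HCl
Reagents that add atoms: iodomethane, CI
Why: α-Alkylation of the arylacetic acid dianion with methyl iodide should stop at monoalkylation because the dianion is far more nucleophilic than the product carboxylate.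

Step 2
Reactants: 2 2-(5-bromo-2-methoxyphenyl)propanoic acid
Product: 4 5-bromo-3-methylbenzofuran-2(3H)-one (racemic), via phenol acid 3 (not isolated)
Conditions: BBr3 (2.5 equiv), CH2Cl2, −78 → 0 °C; H2O; then TsOH (5 mol %), PhMe, reflux (Dean–Stark)
Reagents that add atoms: none
Why: Lewis-acid O-demethylation frees the phenol, which should close onto the neighbouring carboxyl under acid catalysis (five-membered lactonisation); the C3 centre is racemic here and is reset in step 3.

Step 3
Reactants: 4 5-bromo-3-methylbenzofuran-2(3H)-one; 5 tert-butyl acrylate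
Product: 6 tert-butyl 3-[(3S)-5-bromo-3-methyl-2-oxo-2,3-dihydrobenzofuran-3-yl]propanoate
Conditions: chiral N-spiro binaphthyl quaternary ammonium bromide (2 mol %), Cs2CO3 (0.2 equiv), PhMe (degassed), −40 °C
Reagents that add atoms: none
Why: Chiral ion-pair (phase-transfer) catalysed Michael addition of the benzofuranone enolate to the acrylate should create the quaternary centre (later C4), the enolate face being selected by the chiral ammonium cation (catalyst control).

Step 4
Reactants: 6 tert-butyl 3-[(3S)-5-bromo-3-methyl-2-oxo-2,3-dihydrobenzofuran-3-yl]propanoate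
Product: 7 3-[(3S)-5-bromo-3-methyl-2-oxo-2,3-dihydrobenzofuran-3-yl]propanoic acid
Conditions: TFA/CH2Cl2 (1:3), 0 °C → rt
Reagents that add atoms: none
Why: Acidolysis of the tert-butyl ester (E1 loss of isobutene) should leave the aryl lactone and the quaternary centre untouched.

Step 5
Reactants: 7 3-[(3S)-5-bromo-3-methyl-2-oxo-2,3-dihydrobenzofuran-3-yl]propanoic acid
Product: 9 (3S)-5-bromo-3-(4-diazo-3-oxobutyl)-3-methylbenzofuran-2(3H)-one, via acid chloride 8 (not isolated)
Conditions: (COCl)2 (1.5 equiv), DMF (cat.), CH2Cl2, 0 °C → rt; evaporate; CH2N2 (3 equiv), Et2O, 0 °C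
Reagents that add atoms: diazomethane, C=[N+]=[N-]
Why: Acid chloride formation followed by acylation of diazomethane (first half of the Arndt–Eistert sequence, excess diazomethane taking up HCl) should give the α-diazoketone, the aryl lactone being inert to both reagents.

Step 6
Reactants: 9 (3S)-5-bromo-3-(4-diazo-3-oxobutyl)-3-methylbenzofuran-2(3H)-one
Product: 11 (4S,10R)-9-bromo-1-oxo-heptanoricetexa-5,7,9(20)-trien-19,6-olide, via norcaradiene 10 (not isolated)
Conditions: Rh2(OAc)4 (1 mol %), CH2Cl2 (5 mM, slow addition), 40 °C; filtration through Florisil, used crude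
Reagents that add atoms: none
Why: Intramolecular Buchner reaction: the Rh(II) carbenoid should cyclopropanate the only accessible arene bond (C3a–C4 of the benzofuranone; the ring-fusion bond would give a propellane and benzylic C–H insertion is blocked by the quaternary carbon), and 6π ring opening of the norcaradiene closes rings A and B at once, the C10 centre (10-H anti to the 4-methyl) being dictated by the tether and erased in step 7.

Step 7
Reactants: 11 (4S,10R)-9-bromo-1-oxo-heptanoricetexa-5,7,9(20)-trien-19,6-olide
Product: 12 (4S,5R)-9-bromo-6-hydroxy-1-oxo-heptanoricetexa-6,8,10(20)-trien-19-oic acid (vinylogous acid tautomer)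
Conditions: LiOH·H2O (3 equiv), THF/H2O (3:1, degassed), 0 °C → rt; then 1 M HCl to pH 3, 0 °C
Reagents that add atoms: lithium hydroxide, [Li+].[OH-]
Why: Saponification of the enol lactone releases the C6 enolate, which can ketonise only by protonation at C5, and in base the C10–H (α to C1=O and vinylogous to the new C6=O) should then be lost to give the fully delocalised vinylogous 1,3-diketonate O=C1–C10=C20–C9=C8–C7=C6–O−, the thermodynamic sink that fixes the sp3 C5–H and the C6=C7/C8=C9/C10=C20 triene (ester hydrolysis followed by keto–enol tautomerisation).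

Step 8
Reactants: 12 (4S,5R)-9-bromo-6-hydroxy-1-oxo-heptanoricetexa-6,8,10(20)-trien-19-oic acid
Product: 13 (4S,5R)-9-bromo-1-oxo-heptanoricetexa-6,8,10(20)-trien-19,6-olide
Conditions: DCC (1.1 equiv), DMAP (5 mol %), CH2Cl2, 0 °C → rt
Reagents that add atoms: none
Why: Carbodiimide (Steglich-type) O-acylation of the vinylogous-acid enol by the C4 carboxyl should close the five-membered enol lactone at O6 only (acylation at O1 would need a bridgehead enol ether, C-acylation a four-membered ring), and the cis ring fusion at C5 (5-H syn to the 4-methyl) follows because C5 can epimerise through the keto tautomer and only that epimer lactonises without strain.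

Step 9
Reactants: 13 (4S,5R)-9-bromo-1-oxo-heptanoricetexa-6,8,10(20)-trien-19,6-olide
Product: 14 (1R,4S,5R)-9-bromo-1-hydroxy-heptanoricetexa-6,8,10(20)-trien-19,6-olide
Conditions: (S)-2-methyl-CBS-oxazaborolidine (0.5 equiv), catecholborane (1.5 equiv), PhMe, −78 °C; pH 7 buffer
Reagents that add atoms: none
Why: Corey–Bakshi–Shibata reduction: the (S)-oxazaborolidine binds the ketone with the alkenyl arm (C10) as the large group and should deliver hydride to the α-face, which is also the open axial trajectory of the substrate, giving the 1R (1β) alcohol in a non-nucleophilic medium that spares the acyl-transfer-prone enol lactone.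

Step 10
Reactants: 14 (1R,4S,5R)-9-bromo-1-hydroxy-heptanoricetexa-6,8,10(20)-trien-19,6-olide
Product: 15 (1R,4S,5R)-9-bromo-1-(triethylsilyloxy)-heptanoricetexa-6,8,10(20)-trien-19,6-olide
Conditions: TESCl (1.3 equiv), imidazole (2 equiv), DMF, 0 °C
Reagents that add atoms: chlorotriethylsilane, CC[Si](Cl)(CC)CC
Why: Standard silylation of the secondary alcohol under non-alkoxide conditions avoids transannular attack of a C1 alkoxide on the lactone carbonyl, and the TES group can later leave in the same acid step as the tert-butyl ether.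

Step 11
Reactants: 16 3,4-di-tert-butoxycyclobut-3-ene-1,2-dione (di-tert-butyl squarate)
Product: 18 3-tert-butoxy-4-isopropylcyclobut-3-ene-1,2-dione, via chloromagnesium alkoxide 17 (not isolated)
Conditions: iPrMgCl (1.05 equiv), THF, −78 °C; TFAA (1.2 equiv), −78 °C → rt
Reagents that add atoms: isopropylmagnesium chloride, CC(C)[Mg]Cl
Why: 1,2-Addition of the Grignard reagent to one squarate carbonyl, then trifluoroacetylation, ionisation to the alkoxy-stabilised cyclobutenyl cation and loss of the tert-butyl group should give the 3-alkyl-4-alkoxycyclobutenedione (standard squarate transposition).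

Step 12
Reactants: 15 (1R,4S,5R)-9-bromo-1-(triethylsilyloxy)-heptanoricetexa-6,8,10(20)-trien-19,6-olide; 18 3-tert-butoxy-4-isopropylcyclobut-3-ene-1,2-dione
Product: 20 3-tert-butoxy-4-hydroxy-2-isopropyl-4-(C9-alkenyl)cyclobut-2-en-1-one (alkenyl = 15 without Br; carbinol epimers), via vinyllithium 19 (not isolated)
Conditions: t-BuLi (2.05 equiv), THF/Et2O/pentane (4:1:1), −100 °C, 5 min; then 18 (1.3 equiv), −100 → −78 °C; sat. aq. NH4Cl, −78 °C; used crude
Reagents that add atoms: none
Why: Bromine–lithium exchange at −100 °C should outrun attack on the pivalate-like (α-quaternary) lactone, and the vinyllithium adds 1,2 to the more electrophilic carbonyl of the dione (the one that is not part of the vinylogous ester; squarate addition of the Moore–Liebeskind type), which places O-tBu next to the future C11 and iPr next to the future C14, the carbinol centre forming as an inconsequential mixture.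

Step 13
Reactants: 20 3-tert-butoxy-4-hydroxy-2-isopropyl-4-(C9-alkenyl)cyclobut-2-en-1-one
Product: 24 12-O-tert-butyl-1-O-triethylsilyl derivative of the target, via dienylketene 21 (not isolated), via cyclohexadienone 22 (not isolated), via hydroquinone 23 (not isolated)
Conditions: PhMe (0.01 M, degassed), 85–90 °C, 2–3 h; then rt, Ag2O (1.5 equiv), 30 min
Reagents that add atoms: none
Why: Heating should open the strained cyclobutenone by 4π-conrotatory electrocyclic ring opening (C11–C14 bond cleaved), the carbinol OH rotating outward so that the cycloheptatrienyl group lies cis to the ketene in 21; 6π-disrotatory electrocyclisation onto C8 then gives cyclohexadienone 22, which enolises to hydroquinone 23, and Ag2O oxidises 23 to the quinone. The closest known reaction type is the Moore–Liebeskind thermal ring expansion of 4-alkenyl-4-hydroxycyclobutenones (squarate benzannulation). Only ring C is closed, a six-membered carbocycle formed in the pericyclic 6π mode through the new C8–C14 bond, driven by release of cyclobutene strain and by aromatisation. No new stereocentre survives, since the carbinol carbon and the transient sp3 C8 of 22 become sp2, and C1, C4 and C5 are spectators. The step needs closure onto C8 and not C20 (secured because C8=C9 is the only double bond at C9), the O/OtBu/iPr/O pattern (fixed by the regiochemistry of step 12) and an intact C5–H triene, which a temperature of at most 90 °C should secure because it lies below the onset of [1,5]-hydrogen shifts in cycloheptatrienes.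

Step 14
Reactants: 24 12-O-tert-butyl-1-O-triethylsilyl derivative of the target
Product: 25 target
Conditions: TFA/CH2Cl2 (1:5), 0 °C, 30 min; then H2O/THF, rt
Reagents that add atoms: none
Why: Acidolysis should cleave the tert-butyl vinylogous ester (isobutene loss) to the hydroxyquinone and, with water, the TES ether, while the α-quaternary enol lactone and the electron-poor allylic alcohol tolerate brief TFA exposure.

**Compound list**

1 | 2-(5-bromo-2-methoxyphenyl)acetic acid | COc1ccc(Br)cc1CC(=O)O | starting material
2 | 2-(5-bromo-2-methoxyphenyl)propanoic acid (racemic) | COc1ccc(Br)cc1C(C)C(=O)O | intermediate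
3 | 2-(5-bromo-2-hydroxyphenyl)propanoic acid (racemic) | Oc1ccc(Br)cc1C(C)C(=O)O | intermediate (not isolated)
4 | 5-bromo-3-methylbenzofuran-2(3H)-one (racemic) | CC1C(=O)Oc2ccc(Br)cc12 | intermediate
5 | tert-butyl acrylate | C=CC(=O)OC(C)(C)C | starting material
6 | tert-butyl 3-[(3S)-5-bromo-3-methyl-2-oxo-2,3-dihydrobenzofuran-3-yl]propanoate | C[C@@]1(CCC(=O)OC(C)(C)C)C(=O)Oc2ccc(Br)cc12 | intermediate
7 | 3-[(3S)-5-bromo-3-methyl-2-oxo-2,3-dihydrobenzofuran-3-yl]propanoic acid | C[C@@]1(CCC(=O)O)C(=O)Oc2ccc(Br)cc12 | intermediate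
8 | 3-[(3S)-5-bromo-3-methyl-2-oxo-2,3-dihydrobenzofuran-3-yl]propanoyl chloride | C[C@@]1(CCC(=O)Cl)C(=O)Oc2ccc(Br)cc12 | intermediate (not isolated)
9 | (3S)-5-bromo-3-(4-diazo-3-oxobutyl)-3-methylbenzofuran-2(3H)-one | C[C@@]1(CCC(=O)C=[N+]=[N-])C(=O)Oc2ccc(Br)cc12 | intermediate
10 | norcaradiene valence isomer of 11 (cyclopropane C5–C10–C20, all-cis fused, 4S) | O=C1CC[C@]2(C)C(=O)OC3=CC=C(Br)C4C1C234 | intermediate (not isolated)
11 | (4S,10R)-9-bromo-1-oxo-heptanoricetexa-5,7,9(20)-trien-19,6-olide (kinetic Buchner cycloheptatriene, 10-H anti to 4-CH3) | O=C1CC[C@]2(C)C(=O)OC3=C2[C@H]1C=C(Br)C=C3 | intermediate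
12 | (4S,5R)-9-bromo-6-hydroxy-1-oxo-heptanoricetexa-6,8,10(20)-trien-19-oic acid (vinylogous acid; keto tautomers possible) | O=C1CC[C@](C)(C(=O)O)[C@H]2C1=CC(Br)=CC=C2O | intermediate
13 | (4S,5R)-9-bromo-1-oxo-heptanoricetexa-6,8,10(20)-trien-19,6-olide (cis-fused enol lactone) | BrC1=CC=C2OC(=O)[C@@]3(C)CCC(=O)C(=C1)[C@@H]23 | intermediate
14 | (1R,4S,5R)-9-bromo-1-hydroxy-heptanoricetexa-6,8,10(20)-trien-19,6-olide | BrC1=CC=C2OC(=O)[C@@]3(C)CC[C@@H](O)C(=C1)[C@@H]23 | intermediate
15 | (1R,4S,5R)-9-bromo-1-(triethylsilyloxy)-heptanoricetexa-6,8,10(20)-trien-19,6-olide | BrC1=CC=C2OC(=O)[C@@]3(C)CC[C@@H](O[Si](CC)(CC)CC)C(=C1)[C@@H]23 | intermediate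
16 | 3,4-di-tert-butoxycyclobut-3-ene-1,2-dione | CC(C)(C)OC1=C(OC(C)(C)C)C(=O)C1=O | starting material
17 | chloromagnesium 2,3-di-tert-butoxy-1-isopropyl-4-oxocyclobut-2-en-1-olate | CC(C)C1(O[Mg]Cl)C(=O)C(OC(C)(C)C)=C1OC(C)(C)C | intermediate (not isolated)
18 | 3-tert-butoxy-4-isopropylcyclobut-3-ene-1,2-dione | CC(C)C1=C(OC(C)(C)C)C(=O)C1=O | intermediate
19 | C9 vinyllithium derived from 15 | [Li]C1=CC=C2OC(=O)[C@@]3(C)CC[C@@H](O[Si](CC)(CC)CC)C(=C1)[C@@H]23 | intermediate (not isolated)
20 | 3-tert-butoxy-4-hydroxy-2-isopropyl-4-(C9-alkenyl)cyclobut-2-en-1-one (carbinol epimers) | CC(C)C1=C(OC(C)(C)C)C(O)(C2=CC=C3OC(=O)[C@@]4(C)CC[C@@H](O[Si](CC)(CC)CC)C(=C2)[C@@H]34)C1=O | intermediate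
21 | dienylketene from ring opening of 20 | CC(C)C(=C=O)C(OC(C)(C)C)=C(O)C1=CC=C2OC(=O)[C@@]3(C)CC[C@@H](O[Si](CC)(CC)CC)C(=C1)[C@@H]23 | intermediate (not isolated)
22 | cyclohexa-2,4-dienone from 6π closure (sp3 C8–H) | CC(C)C1=C(OC(C)(C)C)C(O)=C2C(C=C3OC(=O)[C@@]4(C)CC[C@@H](O[Si](CC)(CC)CC)C(=C2)[C@@H]34)C1=O | intermediate (not isolated)
23 | 11,14-hydroquinone (12-O-tBu, 1-O-TES) | CC(C)c1c(OC(C)(C)C)c(O)c2c(c1O)C=C1OC(=O)[C@@]3(C)CC[C@@H](O[Si](CC)(CC)CC)C(=C2)[C@@H]13 | intermediate (not isolated)
24 | 12-O-tert-butyl-1-O-triethylsilyl derivative of the target | CC(C)C1=C(OC(C)(C)C)C(=O)C2=C(C=C3OC(=O)[C@@]4(C)CC[C@@H](O[Si](CC)(CC)CC)C(=C2)[C@@H]34)C1=O | intermediate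
25 | target (1R,4S,5R) | CC(C)C1=C(O)C(=O)C2=C(C=C3OC(=O)[C@@]4(C)CC[C@@H](O)C(=C2)[C@@H]34)C1=O | target

**Step count and risks**

Total step count: 14. Longest linear sequence: 13 (steps 1–10, 12, 13, 14); step 11 is a one-step side branch.

Steps most likely to fail:

1. Step 7. What may go wrong: enolisation of 11 at C10 followed by γ-protonation (base-induced conjugation to the tetrasubstituted enone isomer, whose saturated lactone hydrolyses slowly) may outrun saponification of the enol lactone, so that the material does not funnel into the vinylogous diketonate. The fallback sets out from 7 and comes back at 12, and blocks C10 with a removable ester. Acid 7 would be converted with carbonyldiimidazole and magnesium ethyl malonate into ethyl 5-[(3S)-5-bromo-3-methyl-2-oxo-2,3-dihydrobenzofuran-3-yl]-3-oxopentanoate F1. Diazo transfer (4-acetamidobenzenesulfonyl azide, Et3N, MeCN) would give ethyl 2-diazo-5-[(3S)-5-bromo-3-methyl-2-oxo-2,3-dihydrobenzofuran-3-yl]-3-oxopentanoate F2. Rh2(OAc)4 would then effect the same arene cyclopropanation and ring expansion through an acceptor–acceptor carbenoid to give the 10-ethoxycarbonyl analogue of 11 F3, which has no C10–H and cannot conjugate. LiOH would open its enol lactone (ketonisation possible only at C5) and saponify the ester, and acidification with gentle warming would decarboxylate the β-keto acid to give 12.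

2. Step 12. What may go wrong: attack of tert-butyllithium or of the vinyllithium on the enol lactone, or proton abstraction at C5, may compete with halogen–metal exchange and 1,2-addition. The fallback sets out from 15 and comes back at 20. Bromine–magnesium exchange with lithium tributylmagnesate (THF, −78 → −40 °C) would give the ester-tolerant lithium dibutyl(C9-alkenyl)magnesate of 15 F4, which would be added to dione 18 at −78 °C and worked up with NH4Cl to give 20.

3. Step 3. What may go wrong: facial discrimination of the small 3-methyl enolate by the chiral cation may be poor, or base may open the lactone. The fallback sets out from 4 and 5 and comes back at 6. A DBU-catalysed (10 mol %, PhMe) Michael addition would give racemic tert-butyl 3-(5-bromo-3-methyl-2-oxo-2,3-dihydrobenzofuran-3-yl)propanoate F5, from which the (S)-enantiomer 6 would be separated by preparative chiral SFC.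

**Further compounds**

F1 | step 7 | ethyl 5-[(3S)-5-bromo-3-methyl-2-oxo-2,3-dihydrobenzofuran-3-yl]-3-oxopentanoate | CCOC(=O)CC(=O)CC[C@]1(C)C(=O)Oc2ccc(Br)cc12
F2 | step 7 | ethyl 2-diazo-5-[(3S)-5-bromo-3-methyl-2-oxo-2,3-dihydrobenzofuran-3-yl]-3-oxopentanoate | CCOC(=O)C(=[N+]=[N-])C(=O)CC[C@]1(C)C(=O)Oc2ccc(Br)cc12
F3 | step 7 | 10-ethoxycarbonyl analogue of 11 ((4S)-9-bromo-10-ethoxycarbonyl-1-oxo-heptanoricetexa-5,7,9(20)-trien-19,6-olide) | O=C1CC[C@]2(C)C(=O)OC3=C2C1(C(=O)OCC)C=C(Br)C=C3
F4 | step 12 | lithium dibutyl(C9-alkenyl)magnesate of 15 | [Li+].CCCC[Mg-](CCCC)C1=CC=C2OC(=O)[C@@]3(C)CC[C@@H](O[Si](CC)(CC)CC)C(=C1)[C@@H]23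
F5 | step 3 | racemic tert-butyl 3-(5-bromo-3-methyl-2-oxo-2,3-dihydrobenzofuran-3-yl)propanoate | CC1(CCC(=O)OC(C)(C)C)C(=O)Oc2ccc(Br)cc12
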